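Which flask holds more target after 5.0 h: autumn, kept at 0 °C, or summer, warmed to 40 °C at 1.5 h?

| flask | substrate | temperature | remark | time |
|---|---|---|---|---|
| elm | 2.1 M | 10 °C | run made earlier |  |
| birch | 2.1 M | 32 °C | run made earlier |  |
| autumn | 1.5 M |  | at 0 °C throughout | 5.0 h |
| summer | 1.5 M |  | at 0 °C until 1.5 h, from then on at 40 °C | 5.0 h |

- the winner by amount of target, in percent of the substrate charged; "neither" if no more than 2 percentage points parts them (autumn / summer / neither)
- how much target is there at the end, in percent of the substrate charged: autumn
- how much target is there at the end, in percent of the substrate charged: summer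

- elm (time / min: target / %, substrate / %): 6.00: 0.1, 77.8; 20.0: 1.6, 42.2; 30.0: 4.8, 29.3; 50.0: 14.7, 13.1; 80.0: 32.7, 5.4; 90.0: 38.1, 3.6; 120: 53.0, 2.6
- birch (time / min: target / %, substrate / %): 2.00: 3.0, 38.6; 6.00: 30.2, 12.0; 10.0: 58.3, 5.8; 15.0: 78.9, 3.2; 25.0: 91.9, 0.2; 30.0: 93.9, 0.7; 40.0: 95.4, 0.2

(scatter of a reading: 0.5 percentage points)

- what was read earlier has a scatter of 0.5 percentage points, one standard deviation

My zero of the scale is the symmetric case: if the steps between substrate and target shared one activation energy, a change of temperature would merely reset the clock, and the elm and birch tables would become one table once their times are scaled. So I read them side by side. The elm row at 80.0 min and the birch row at 6.00 min hold 32.7 % and 30.2 % target, which makes their time ratio, my clock factor F = 13.3, a fair pairing. The rows with ratio 12.0 put birch ahead, 58.3 % against 53.0 %, and those with ratio 15.0 put elm ahead, 4.8 % against 3.0 %, so F is bracketed. The substrate column of the first pair, 5.4 % against 12.0 %, does not scale, so the symmetry is claimed for the target column, which is the one asked about.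

Through the Arrhenius law, F gives E, the apparent activation energy of the target clock, 84.6 kJ/mol. With E, autumn's 5.0 h counts as 80.5 min of elm time, so I read autumn from the elm row at 80.0 min: 32.7 %. This assumes that percentages ignore the charge, which the runs cannot test, since both hold 2.1 M. Summer's two stretches count as 494 min of birch time, far more than the 40.0 min of the last birch row, so I put summer at about that row's 95.4 %, more than autumn.

The forecast says summer, with autumn at 29 % and summer at 96 %, holding that in the cold “both steps run about four times slower”; its autumn is lower than mine.

The simulation gives summer, with autumn at 34.0 % and summer at 97.1 %.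

    intermediate D → target (k = 0.00877 /min, Ea = 87.0 kJ/mol)
    intermediate A → intermediate C (k = 0.206 /min, Ea = 79.0 kJ/mol)
    substrate ⇌ intermediate B (K = 5.03, k = 0.00302 /min, Ea = 87.0 kJ/mol, ΔH = −42.0 kJ/mol)
    intermediate A → side product (k = 0.00517 /min, Ea = 85.0 kJ/mol)
    substrate → intermediate A (k = 0.00928 /min, Ea = 79.0 kJ/mol)
    intermediate C → intermediate D (k = 0.00615 /min, Ea = 84.0 kJ/mol)
    (constants at 0 °C)

Autumn stands 1.3 percentage points above the elm reading I took for it and 5 points above the forecast. The same reckoning goes to a neighbour, autumn's flask run at −15 °C: with E, its 5.0 h counts as 9.25 min of elm time, between the elm rows at 6.00 min and 20.0 min, whose target reads 0.1 % and 1.6 %, and that neighbour holds 0.212 % target.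

(The data stem from a simulated flask with constants of no real substance; the scatter is artificial.)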